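## Retrosynthetic overview
1. The target comes from its octasilyl ether by a single fluoride deprotection at the end.
2. Ring C (the methylcyclohexene) comes from a rhodium-catalysed one-carbon ring expansion of a vinylcyclopropane. The C2–C4 cyclopropane bond is cleaved and a ring B benzylidene, released from the aldehyde tosylhydrazone, is inserted between C4 and the isopropenyl CH2. This forms C4–C5 and C5–C6, and the alkene ends up at C1=C2.
3. The vinylcyclopropane comes from the ring A/ring D chalcone and methallyl bromide through a chiral sulfonium allylide. This forms C2–C3 and C2–C4 and sets C3.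
4. The chalcone comes from the ring A acetophenone and the stilbene aldehyde. The stilbene comes from a Heck coupling of the 5-iodo aldehyde with the ring E styrene, itself made by C–H borylation and vinylation.
5. All four arenes come from resorcinol. The cyclopropane is formed first, and ring C is then made by expanding it.

Labels: ring C is C1(CH3)=C2H–C3H(ring D)–C4H(CO–ring A)–C5H(ring B)–C6H2. Ring E is the outer 3,5-dioxygenated stilbene ring. TBS = tert-butyldimethylsilyl and TIPS = triisopropylsilyl.

Assumption: the camphor-derived sulfide is taken to be the enantiomer that induces the (R) configuration at the aryl-bearing carbon.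

## Route

Step 1
Reactants: 1 resorcinol
Product: 2 2,4-dihydroxybenzaldehyde
Conditions: POCl3, DMF, MeCN, -15 to 25 °C; then H2O, 50 °C
Reagents that add atoms: N,N-dimethylformamide CN(C)C=O; water O
Why: Vilsmeier–Haack formylation, in which the chloroiminium ion attacks the most activated and least hindered position (para to one OH, ortho to the other) and hydrolysis frees the aldehyde.

Step 2
Reactants: 2 2,4-dihydroxybenzaldehyde
Product: 3 2,4-bis(tert-butyldimethylsilyloxy)benzaldehyde
Conditions: TBSCl (2.5 equiv), imidazole, DMF, 25 °C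
Reagents that add atoms: tert-butyldimethylsilyl chloride CC(C)(C)[Si](C)(C)Cl
Why: Imidazole-promoted silyl ether formation masks both phenols against the ylide, carbene and palladium chemistry that follows, and 3 serves both ring B and ring D.

Step 3
Reactants: 3 2,4-bis(tert-butyldimethylsilyloxy)benzaldehyde
Product: 4 2,4-bis(tert-butyldimethylsilyloxy)-5-iodobenzaldehyde
Conditions: NIS (1.05 equiv), TFA (10 mol %), MeCN, 0 to 25 °C, dark
Reagents that add atoms: N-iodosuccinimide O=C1CCC(=O)N1I
Why: Electrophilic aromatic iodination goes to C5, which is para to the 2-silyloxy group, ortho to the 4-silyloxy group and meta to the aldehyde, whereas C3 is shielded by two silyloxy neighbours.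

Step 4
Reactants: 1 resorcinol
Product: 5 1,3-bis(triisopropylsilyloxy)benzene
Conditions: TIPSCl (2.3 equiv), imidazole, DMF, 25 °C
Reagents that add atoms: triisopropylsilyl chloride CC(C)[Si](Cl)(C(C)C)C(C)C
Why: Silyl ether formation, with TIPS chosen for ring E because it survives the aqueous phosphate of step 5 and still leaves with fluoride in step 12.

Step 5
Reactants: 5 1,3-bis(triisopropylsilyloxy)benzene; 6 vinyl bromide
Product: 8 3,5-bis(triisopropylsilyloxy)styrene, via arylboronate 7 (not isolated)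
Conditions: [Ir(OMe)(cod)]2 (1.5 mol %), dtbpy (3 mol %), B2pin2 (1.0 equiv), THF, 80 °C; then 6 (1 M in THF), Pd(dppf)Cl2 (3 mol %), K3PO4, H2O, 60 °C
Reagents that add atoms: none
Why: Sterically controlled iridium-catalysed C–H borylation reaches the only C–H bond without an ortho substituent (C5), and the crude boronate undergoes Suzuki–Miyaura vinylation in the same flask.

Step 6
Reactants: 4 2,4-bis(tert-butyldimethylsilyloxy)-5-iodobenzaldehyde; 8 3,5-bis(triisopropylsilyloxy)styrene
Product: 9 (E)-stilbene aldehyde 2,4-bis(TBSO)-5-[2-(3,5-bis(TIPSO)phenyl)ethenyl]benzaldehyde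
Conditions: Pd(OAc)2 (5 mol %), P(o-tol)3 (10 mol %), Et3N, DMF, 80 °C
Reagents that add atoms: none
Why: Mizoroki–Heck reaction, where syn insertion at the unsubstituted styrene terminus and syn β-hydride elimination give only the E-stilbene, and the amine base leaves the aryl silyl ethers intact.

Step 7
Reactants: 1 resorcinol; 10 acetic acid
Product: 11 2,4-dihydroxyacetophenone
Conditions: ZnCl2 (1.2 equiv), 10 as solvent, 140 °C
Reagents that add atoms: none
Why: Nencki reaction (ZnCl2-mediated Friedel–Crafts acylation) acylates resorcinol at C4 and stops there because the chelated ketone deactivates the ring.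

Step 8
Reactants: 11 2,4-dihydroxyacetophenone
Product: 12 2,4-bis(tert-butyldimethylsilyloxy)acetophenone
Conditions: TBSCl (2.6 equiv), imidazole, DMAP (10 mol %), DMF, 50 °C
Reagents that add atoms: tert-butyldimethylsilyl chloride CC(C)(C)[Si](C)(C)Cl
Why: Silyl ether formation, with gentle heating and DMAP to overcome the hydrogen bond of the ortho phenol to the ketone.

Step 9
Reactants: 12 2,4-bis(tert-butyldimethylsilyloxy)acetophenone; 9 (E)-stilbene aldehyde
Product: 15 (E)-chalcone carrying ring A on the carbonyl carbon and ring D on the β-carbon, via enol silane 13 (not isolated), via silyloxy ketone 14 (not isolated)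
Conditions: TMSOTf (2.3 equiv), i-Pr2NEt (2.6 equiv), CH2Cl2, 0 to 25 °C
Reagents that add atoms: none
Why: One-pot enol silane formation, Mukaiyama aldol addition and elimination, in which the very electron-rich ring D lets the β-silyloxy group ionise under TMSOTf and the amine removes the α-proton, so the E-chalcone forms without hydroxide or alkoxide that would strip the aryl silyl ethers.

Step 10
Reactants: 15 (E)-chalcone; 16 3-bromo-2-methylprop-1-ene
Product: 19 vinylcyclopropane [(1R,2R,3S)-2-(ring D aryl)-3-(prop-1-en-2-yl)cyclopropyl](ring A aryl)methanone, via sulfonium bromide 17 (not isolated), via sulfonium ylide 18 (not isolated)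
Conditions: exo-3-(methylsulfanyl)isoborneol (1.2 equiv, from camphor of the enantiomeric series that gives 19), 16, acetone, 25 °C, 24 h; evaporate; KOt-Bu (1.2 equiv), THF, -78 °C; then 15, -78 to -40 °C
Reagents that add atoms: none
Why: Corey–Chaykovsky-type Michael-initiated ring closure of a chiral sulfonium allylide, a known route from chalcones to enantioenriched vinylcyclopropanes: the ylide carbon adds to one face of the chalcone β-carbon (the sulfide hydroxyl holds the carbonyl group through potassium) and sets C3 as R, the enolate then displaces the sulfide with aroyl and aryl trans, and the configuration at C2 is irrelevant because C2 becomes sp2 in step 11.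

Step 11
Reactants: 19 vinylcyclopropane; 3 2,4-bis(tert-butyldimethylsilyloxy)benzaldehyde
Product: 22 octasilyl ether of the target in the (1R,2R,6S) all-trans configuration, via tosylhydrazone 20 (not isolated), via aryldiazomethane 21 (not isolated)
Conditions: 3 (1.5 equiv), TsNHNH2 (1.5 equiv), 4 Å MS, 1,4-dioxane, 25 °C; NaN(SiMe3)2 (1.5 equiv), 0 °C; then 19, [Rh(cod)Cl]2 (5 mol %), P(OPh)3 (10 mol %), BnEt3NCl (10 mol %), 45 °C; then DBU (20 mol %), 25 °C
Reagents that add atoms: none
Why: Proposed new method: monovalent rhodium binds the isopropenyl group and inserts into the adjacent C2–C4 cyclopropane bond (weakened by the vinyl donor and the ketone acceptor) to give a six-membered rhodacycle with a σ-allyl carbon at C6, a rhodium enolate at C4 and a cis C1=C2 bond; diazoalkane 21, released slowly from 20, forms a rhodium carbene, the allyl carbon migrates from rhodium to the carbene carbon (1,2-shift, C5–C6 bond) and C4–C5 reductive elimination from the seven-membered rhodacycle closes ring C, so the three-membered ring grows to the six-membered ring with one inserted carbon; C3 is not touched and keeps its configuration, ring B takes the equatorial site on C5 cis to ring D in the chair-like elimination, and DBU brings C4 to the all-equatorial trans,trans arrangement; the closest known reaction types are the rhodium-catalysed carbonylative [5+1] ring expansion of vinylcyclopropanes and the capture of metallacycles or rhodium alkyls by diazo-derived carbenes through migratory insertion.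

Step 12
Reactants: 22 octasilyl ether of the target
Product: 23 target [(1R,2R,6S)-6-(2,4-dihydroxyphenyl)-2-{5-[(E)-2-(3,5-dihydroxyphenyl)ethenyl]-2,4-dihydroxyphenyl}-4-methylcyclohex-3-en-1-yl](2,4-dihydroxyphenyl)methanone
Conditions: TBAF (10 equiv), AcOH (10 equiv), THF, 0 to 25 °C, argon
Reagents that add atoms: none
Why: Fluoride-driven cleavage of all eight aryl silyl ethers, with acetic acid buffering the phenoxides so that neither the acid-sensitive ortho-hydroxyaryl/trisubstituted alkene pair nor the C4 stereocentre is disturbed.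

## Compound list
1 | resorcinol | Oc1cccc(O)c1 | starting material
2 | 2,4-dihydroxybenzaldehyde | O=Cc1ccc(O)cc1O | intermediate
3 | 2,4-bis(tert-butyldimethylsilyloxy)benzaldehyde | O=Cc1ccc(O[Si](C)(C)C(C)(C)C)cc1O[Si](C)(C)C(C)(C)C | intermediate
4 | 2,4-bis(tert-butyldimethylsilyloxy)-5-iodobenzaldehyde | O=Cc1cc(I)c(O[Si](C)(C)C(C)(C)C)cc1O[Si](C)(C)C(C)(C)C | intermediate
5 | 1,3-bis(triisopropylsilyloxy)benzene | CC(C)[Si](Oc1cccc(O[Si](C(C)C)(C(C)C)C(C)C)c1)(C(C)C)C(C)C | intermediate
6 | vinyl bromide | C=CBr | starting material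
7 | 2-[3,5-bis(triisopropylsilyloxy)phenyl]-4,4,5,5-tetramethyl-1,3,2-dioxaborolane (not isolated) | CC1(C)OB(OC1(C)C)c1cc(O[Si](C(C)C)(C(C)C)C(C)C)cc(O[Si](C(C)C)(C(C)C)C(C)C)c1 | intermediate
8 | 3,5-bis(triisopropylsilyloxy)styrene | C=Cc1cc(O[Si](C(C)C)(C(C)C)C(C)C)cc(O[Si](C(C)C)(C(C)C)C(C)C)c1 | intermediate
9 | 2,4-bis(TBSO)-5-[(E)-2-(3,5-bis(TIPSO)phenyl)ethenyl]benzaldehyde | O=Cc1cc(/C=C/c2cc(O[Si](C(C)C)(C(C)C)C(C)C)cc(O[Si](C(C)C)(C(C)C)C(C)C)c2)c(O[Si](C)(C)C(C)(C)C)cc1O[Si](C)(C)C(C)(C)C | intermediate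
10 | acetic acid | CC(=O)O | starting material
11 | 2,4-dihydroxyacetophenone | CC(=O)c1ccc(O)cc1O | intermediate
12 | 2,4-bis(tert-butyldimethylsilyloxy)acetophenone | CC(=O)c1ccc(O[Si](C)(C)C(C)(C)C)cc1O[Si](C)(C)C(C)(C)C | intermediate
13 | trimethylsilyl enol ether of 12 (not isolated) | C=C(O[Si](C)(C)C)c1ccc(O[Si](C)(C)C(C)(C)C)cc1O[Si](C)(C)C(C)(C)C | intermediate
14 | β-(trimethylsilyloxy) ketone from 13 and 9, racemic (not isolated) | O=C(CC(O[Si](C)(C)C)c1cc(/C=C/c2cc(O[Si](C(C)C)(C(C)C)C(C)C)cc(O[Si](C(C)C)(C(C)C)C(C)C)c2)c(O[Si](C)(C)C(C)(C)C)cc1O[Si](C)(C)C(C)(C)C)c1ccc(O[Si](C)(C)C(C)(C)C)cc1O[Si](C)(C)C(C)(C)C | intermediate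
15 | (E)-chalcone, ring A on C=O and ring D (with the E-stilbene) on the β-carbon | O=C(/C=C/c1cc(/C=C/c2cc(O[Si](C(C)C)(C(C)C)C(C)C)cc(O[Si](C(C)C)(C(C)C)C(C)C)c2)c(O[Si](C)(C)C(C)(C)C)cc1O[Si](C)(C)C(C)(C)C)c1ccc(O[Si](C)(C)C(C)(C)C)cc1O[Si](C)(C)C(C)(C)C | intermediate
16 | 3-bromo-2-methylprop-1-ene (methallyl bromide) | C=C(C)CBr | starting material
17 | S-methyl-S-(2-methylallyl)sulfonium bromide of exo-3-sulfanylisoborneol (not isolated; configuration of the isoborneol unit not encoded in the SMILES of 17 and 18) | CC12CCC(C1(C)C)C([S+](C)CC(C)=C)C2O.[Br-] | intermediate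
18 | sulfonium allylide from 17 (not isolated) | CC12CCC(C1(C)C)C([S+](C)[CH-]C(C)=C)C2O | intermediate
19 | (1R,2R,3S)-vinylcyclopropane, aroyl trans to both ring D and isopropenyl | CC(=C)[C@H]1[C@@H](c2cc(/C=C/c3cc(O[Si](C(C)C)(C(C)C)C(C)C)cc(O[Si](C(C)C)(C(C)C)C(C)C)c3)c(O[Si](C)(C)C(C)(C)C)cc2O[Si](C)(C)C(C)(C)C)[C@@H]1C(=O)c1ccc(O[Si](C)(C)C(C)(C)C)cc1O[Si](C)(C)C(C)(C)C | intermediate
20 | (E)-N-tosylhydrazone of 3 (not isolated) | Cc1ccc(S(=O)(=O)N/N=C/c2ccc(O[Si](C)(C)C(C)(C)C)cc2O[Si](C)(C)C(C)(C)C)cc1 | intermediate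
21 | [2,4-bis(TBSO)phenyl]diazomethane (not isolated) | [N-]=[N+]=Cc1ccc(O[Si](C)(C)C(C)(C)C)cc1O[Si](C)(C)C(C)(C)C | intermediate
22 | octasilyl ether of the target (six TBS, two TIPS), (1R,2R,6S), all-trans | CC1=C[C@@H](c2cc(/C=C/c3cc(O[Si](C(C)C)(C(C)C)C(C)C)cc(O[Si](C(C)C)(C(C)C)C(C)C)c3)c(O[Si](C)(C)C(C)(C)C)cc2O[Si](C)(C)C(C)(C)C)[C@H](C(=O)c2ccc(O[Si](C)(C)C(C)(C)C)cc2O[Si](C)(C)C(C)(C)C)[C@@H](c2ccc(O[Si](C)(C)C(C)(C)C)cc2O[Si](C)(C)C(C)(C)C)C1 | intermediate
23 | CNP0327388.2 | CC1=C[C@@H](c2cc(/C=C/c3cc(O)cc(O)c3)c(O)cc2O)[C@H](C(=O)c2ccc(O)cc2O)[C@@H](c2ccc(O)cc2O)C1 | target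

## Step count and risks
Total step count: 12. Longest linear sequence: 8 steps (steps 1, 2, 3, 6, 9, 10, 11, 12, from resorcinol).

**Step 11 (the proposed new ring expansion).** Four failure modes are foreseen:
- direct reductive elimination of the rhodacycle to the cyclopentene;
- dimerisation of the electron-rich carbene;
- isomerisation of the donor–acceptor cyclopropane to a dihydrofuran;
- the wrong epimer at C5.

The fallback uses known chemistry, sets out from 12, 3, 9 and 16, and comes back to the route at 23. Ketone 12 and aldehyde 3 are condensed under the conditions of step 9, through enol silane 13 and the silyloxy ketone F1, to the persilylated chalcone F2. BCl3 (1 equiv, CH2Cl2, -78 °C) removes only the silyl group chelated to the ketone and gives the 2'-hydroxychalcone F3. Bromide 16 and PPh3 give (2-methylallyl)triphenylphosphonium bromide F4. Its deprotonation with n-BuLi gives the phosphorus ylide F5, which olefinates aldehyde 9. Equilibration with a trace of I2 then gives the (E)-dehydroprenyl diene F6. The known enantioselective Diels–Alder reaction of 2'-hydroxychalcones with such dienes follows, under a chiral borate made from BH3·THF, AcOH and the VANOL enantiomer appropriate for 23. It gives exo and endo adducts, and the exo adduct F7 is separated and desilylated as in step 12 to 23.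

**Step 10 (asymmetric cyclopropanation).** The chalcone is very electron-rich and ortho-substituted, so addition may be slow and the ee may fall. The fallback replaces asymmetric induction by resolution. It sets out from 15 and 16 and comes back at 19. Tetrahydrothiophene and 16 give 1-(2-methylallyl)tetrahydrothiophenium bromide F8. KOt-Bu converts it into the achiral sulfonium ylide F9, which cyclopropanates 15 at higher temperature. The racemate consists of 19 and the enantiomeric vinylcyclopropane F10, and these are separated by preparative chiral-phase SFC.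

**Step 12 (eightfold desilylation).** The product is an oxidation-prone and acid-sensitive polyphenol, so incomplete cleavage or losses on purification are possible. The fallback sets out from 22 and comes back at 23. Compound 22 is treated with TBAF and the crude phenoxides are acetylated in the same flask (Ac2O, pyridine) to the octaacetate F11. This is stable, can be chromatographed and crystallised, and also allows upgrading of the ee. Mild methanolysis (K2CO3, MeOH, argon, 0 °C), a release known to be tolerated by this family of adducts, then gives 23.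

## Further compounds
F1 | step 11 | β-(trimethylsilyloxy) ketone from 13 and 3, racemic | O=C(CC(O[Si](C)(C)C)c1ccc(O[Si](C)(C)C(C)(C)C)cc1O[Si](C)(C)C(C)(C)C)c1ccc(O[Si](C)(C)C(C)(C)C)cc1O[Si](C)(C)C(C)(C)C
F2 | step 11 | (E)-1,3-bis[2,4-bis(TBSO)phenyl]prop-2-en-1-one | O=C(/C=C/c1ccc(O[Si](C)(C)C(C)(C)C)cc1O[Si](C)(C)C(C)(C)C)c1ccc(O[Si](C)(C)C(C)(C)C)cc1O[Si](C)(C)C(C)(C)C
F3 | step 11 | (E)-3-[2,4-bis(TBSO)phenyl]-1-[2-hydroxy-4-(TBSO)phenyl]prop-2-en-1-one | O=C(/C=C/c1ccc(O[Si](C)(C)C(C)(C)C)cc1O[Si](C)(C)C(C)(C)C)c1ccc(O[Si](C)(C)C(C)(C)C)cc1O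
F4 | step 11 | (2-methylallyl)triphenylphosphonium bromide | C=C(C)C[P+](c1ccccc1)(c1ccccc1)c1ccccc1.[Br-]
F5 | step 11 | (2-methylallylidene)triphenylphosphorane | C=C(C)C=P(c1ccccc1)(c1ccccc1)c1ccccc1
F6 | step 11 | (E)-dehydroprenyl diene of the protected stilbene | C=C(C)/C=C/c1cc(/C=C/c2cc(O[Si](C(C)C)(C(C)C)C(C)C)cc(O[Si](C(C)C)(C(C)C)C(C)C)c2)c(O[Si](C)(C)C(C)(C)C)cc1O[Si](C)(C)C(C)(C)C
F7 | step 11 | exo (all-trans) Diels–Alder adduct, heptasilyl ether with free 2-OH on ring A | CC1=C[C@@H](c2cc(/C=C/c3cc(O[Si](C(C)C)(C(C)C)C(C)C)cc(O[Si](C(C)C)(C(C)C)C(C)C)c3)c(O[Si](C)(C)C(C)(C)C)cc2O[Si](C)(C)C(C)(C)C)[C@H](C(=O)c2ccc(O[Si](C)(C)C(C)(C)C)cc2O)[C@@H](c2ccc(O[Si](C)(C)C(C)(C)C)cc2O[Si](C)(C)C(C)(C)C)C1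
F8 | step 10 | 1-(2-methylallyl)tetrahydrothiophenium bromide | C=C(C)C[S+]1CCCC1.[Br-]
F9 | step 10 | tetrahydrothiophenium 2-methylallylide | C=C(C)[CH-][S+]1CCCC1
F10 | step 10 | (1S,2S,3R)-vinylcyclopropane, enantiomer of 19 | CC(=C)[C@@H]1[C@H](c2cc(/C=C/c3cc(O[Si](C(C)C)(C(C)C)C(C)C)cc(O[Si](C(C)C)(C(C)C)C(C)C)c3)c(O[Si](C)(C)C(C)(C)C)cc2O[Si](C)(C)C(C)(C)C)[C@H]1C(=O)c1ccc(O[Si](C)(C)C(C)(C)C)cc1O[Si](C)(C)C(C)(C)C
F11 | step 12 | octaacetate of the target | CC1=C[C@@H](c2cc(/C=C/c3cc(OC(C)=O)cc(OC(C)=O)c3)c(OC(C)=O)cc2OC(C)=O)[C@H](C(=O)c2ccc(OC(C)=O)cc2OC(C)=O)[C@@H](c2ccc(OC(C)=O)cc2OC(C)=O)C1
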